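The runs are calculated from invented constants, and the scatter is random.

You suspect that slowness will cost target in the flask, but drop that worry: Friday's readings top at 34% by 0.667 min and Saturday's reach 63% by 0.667 min, well before the 3.0 min allowed. Here is what stands.

common to all: substrate 0.050 M

| charge | reagent | remark | time |
|---|---|---|---|
| Friday's | 0.035 M | run made earlier |  |
| Saturday's | 0.079 M | run made earlier |  |
| flask | 0.0525 M |  | 3.0 min |

- Friday's (time / min: target / %): 0.167: 26; 0.250: 29; 0.417: 33; 0.667: 34; 1.00: 32; 1.50: 26; 2.50: 24
- Saturday's (time / min: target / %): 0.167: 45; 0.250: 58; 0.417: 61; 0.667: 63; 1.00: 63; 1.50: 60; 2.50: 51

(each reading ± 1.5 percentage points)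

1. time up to 3.0 min at which target stands highest
2. the amount of target, in percent of the substrate charged, at that time
3. earliest time at which at least nineteen twentieths of that best amount are there, in min
4. latest time at which they still are, in min

- percentages count the substrate that a species holds: one side product counts as two
- candidate steps: substrate + target -> side product; substrate + reagent <-> target + by-product

Reckon on reagent instead. Take each run's top target in moles per mole of reagent charged: Friday's reads 0.486 and Saturday's 0.399. Replace that falling curve by its mean, Y = 0.442, the yield on reagent. Multiply Y by the flask's reagent and divide by its substrate: my top is 46.4%. Take half the spread of the two values as the error of the mean, which is 4.6 percentage points in the flask. Expect the top near 0.667 min, where both runs read high.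

The forecast gave 45% at 0.65 min and a window from 0.36 min to 1.15 min, noting “The flask has 1.05 equivalents of reagent, between Friday's 0.70 and Saturday's 1.58”.

The flask gives 48.4% at 0.641 min, with the window from 0.354 min to 1.21 min. Its yield on reagent is 0.461, and my top fell short by 2 points, less than the error allowed.

    substrate + target → side product (k = 0.690 /M/s)
    substrate + reagent ⇌ target + by-product (K = 14.0, k = 1.40 /M/s)

At 0.114 min in the flask, substrate has a half-life of 0.23 min by the forward step alone, shorter than the 0.53 min of target by its turning into side product. At that moment the forward rate alone uses substrate 4.8 times as fast as the side step. For the neighbour flask with 0.021 M of reagent, Y gives 18.6%, give or take 1.8 points. The computed top there is 20.8%, just outside that error.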